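**Assumptions (one line):** the target's stereochemistry is taken as drawn: ring C‑OAr (R), C‑OH (S), ring CH–side chain (R), side‑chain CH(CH3) (S). The keto/enol form of the curcuminoid is as written, and the carbinol epimers formed in Step 2 are irrelevant because that centre is destroyed in Step 6.

## Retrosynthesis

- The curcuminoid is assembled last by a boron‑mediated (Pabon) condensation of the terpenoid aryl‑ether aldehyde with p‑coumaroylacetone.
- The aryl ether and the cis C–OH come from one Pd(0)‑catalysed cis‑1,4 opening of a vinyl epoxide by vanillin. The epoxide comes from the α‑turmerone‑type diene, a turmerone‑constitution diene.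
- The diene comes from dehydration of an allylic alcohol. The side‑chain ketone comes from a Weinreb amide plus isobutenyl Grignard. The side‑chain CH(CH3) centre is set by CuH asymmetric conjugate reduction of an enoate made by cross‑metathesis of (S)‑carvone.
- No carbocycle is formed; the cyclohexene ring is carried from (S)‑carvone. The only ring made is the epoxide (Step 7), which is opened in Step 8. The aryl rings come from purchased vanillin and 4‑hydroxybenzaldehyde.

## Route

**Step 1**
Reactants: 1 (S)‑(+)‑carvone; 2 ethyl acrylate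
Product: 3 ethyl (2E)‑3‑[(1S)‑4‑methyl‑5‑oxocyclohex‑3‑en‑1‑yl]but‑2‑enoate
Conditions: Hoveyda–Grubbs II (5 mol %), 2 (4 equiv), CH2Cl2, 40 °C, ethylene vented
Reagents that add atoms: ethyl acrylate, C=CC(=O)OCC
Why: Cross‑metathesis joins the 1,1‑disubstituted isopropenyl group to the acrylate to give the trisubstituted E‑enoate. The electron‑poor ring enone does not react and no new stereocentre forms; the ring stereocentre is untouched.

**Step 2**
Reactants: 3
Product: 4 ethyl (2E)‑3‑[(1S)‑5‑hydroxy‑4‑methylcyclohex‑3‑en‑1‑yl]but‑2‑enoate (carbinol epimers, cis major)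
Conditions: NaBH4, CeCl3·7H2O, MeOH, −78 → 0 °C
Reagents that add atoms: none
Why: Luche 1,2‑reduction of the ring ketone leaves the enoate and the alkenes alone. The new carbinol centre is erased in Step 6, so its configuration need not be controlled.

**Step 3**
Reactants: 4
Product: 5 ethyl (3S)‑3‑[(1S)‑5‑hydroxy‑4‑methylcyclohex‑3‑en‑1‑yl]butanoate
Conditions: Cu(OAc)2·H2O (5 mol %), (S)‑DTBM‑SEGPHOS (5.5 mol %), TMDS, t‑BuOH, toluene, 0 °C → rt; then NH4F, MeOH
Reagents that add atoms: none
Why: CuH asymmetric 1,4‑reduction of the (E)‑β,β‑disubstituted enoate; the chiral ligand controls which enoate face receives H and so sets the side‑chain CH(CH3) as S. The ligand enantiomer is the one that gives 3S (confirm in a pilot run). The isolated ring alkene and the alcohol survive, and NH4F removes any O–Si formed.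

**Step 4**
Reactants: 5
Product: 6 (3S)‑N‑methoxy‑N‑methyl‑3‑[(1S)‑5‑hydroxy‑4‑methylcyclohex‑3‑en‑1‑yl]butanamide
Conditions: MeNH(OMe)·HCl (3 equiv), iPrMgCl (6 equiv), THF, −20 → 0 °C
Reagents that add atoms: N,O‑dimethylhydroxylamine, CNOC
Why: Direct Weinreb amidation of the ester (Williams); the alkoxide and alkene are untouched, and the side‑chain stereocentre is β to the carbonyl so it cannot epimerise.

**Step 5**
Reactants: 6
Product: 7 (6S)‑6‑[(1S)‑5‑hydroxy‑4‑methylcyclohex‑3‑en‑1‑yl]‑2‑methylhept‑2‑en‑4‑one (Cb‑epimers)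
Conditions: 2‑methylprop‑1‑enylMgBr (0.5 M in THF, 3 equiv), THF, 0 °C → rt
Reagents that add atoms: 2‑methylprop‑1‑enylmagnesium bromide, CC(C)=C[Mg]Br
Why: Weinreb ketone synthesis. The chelated tetrahedral intermediate prevents over‑addition and releases the enone only on aqueous work‑up; no new stereocentre forms.

**Step 6**
Reactants: 7
Product: 8 (6S)‑2‑methyl‑6‑[(1R)‑4‑methylcyclohexa‑2,4‑dien‑1‑yl]hept‑2‑en‑4‑one (α‑turmerone constitution)
Conditions: Burgess reagent (1.5 equiv), THF, 50 °C; degassed, BHT
Reagents that add atoms: none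
Why: Syn (Ei) dehydration of the allylic alcohol, removing a CH2 hydrogen, gives the conjugated 2‑methylcyclohexa‑1,3‑diene. The carbinol configuration is lost and both other stereocentres are retained. The diene is handled cold and used at once to avoid aromatisation.

**Step 7**
Reactants: 8
Product: 9 vinyl epoxide of the C(CH3)=CH bond of 8 (1‑methyl‑7‑oxabicyclo[4.1.0]hept‑2‑ene core), epoxide O on the face anti to the side chain; side‑chain centres (6S)/(1R) as in 8
Conditions: DMDO (1.0 equiv), acetone, NaHCO3, −20 °C; no acid work‑up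
Reagents that add atoms: dimethyldioxirane, CC1(C)OO1
Why: Electrophilic epoxidation goes to the most electron‑rich trisubstituted alkene of the diene, leaving the disubstituted alkene and the electron‑poor enone. Attack from the face anti to the branched C‑6 substituent sets both epoxide carbons trans to the side chain.

**Step 8**
Reactants: 9; 10 vanillin (4‑hydroxy‑3‑methoxybenzaldehyde)
Product: 11 4‑{[(1R,4S,6R)‑4‑hydroxy‑3‑methyl‑6‑[(2S)‑6‑methyl‑4‑oxohept‑5‑en‑2‑yl]cyclohex‑2‑en‑1‑yl]oxy}‑3‑methoxybenzaldehyde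
Conditions: Pd(PPh3)4 (5 mol %), THF, 0 °C → rt
Reagents that add atoms: vanillin, COc1cc(C=O)ccc1O
Why: Tsuji–Trost‑type 1,4‑addition. Pd(0) opens the epoxide with inversion, and the phenoxide attacks the less hindered secondary allyl terminus anti to Pd. The net result is cis‑1,4: the aryl ether and the OH both lie anti to the side chain, and the alkene moves to Cb=Cc, giving the target ring.

**Step 9**
Reactants: 12 4‑hydroxybenzaldehyde; 13 acetylacetone
Product: 14 (E)‑1‑(4‑hydroxyphenyl)hex‑1‑ene‑3,5‑dione (p‑coumaroylacetone)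
Conditions: 13 (3 equiv)–B2O3 complex, B(OBu)3, n‑BuNH2 (cat.), EtOAc, 40 °C; then 0.4 M HCl, 60 °C
Reagents that add atoms: acetylacetone, CC(=O)CC(C)=O (numbered reactant)
Why: Pabon Knoevenagel condensation on the boron‑chelated 1,3‑diketone. Excess acetylacetone stops the reaction at mono‑condensation, and hot acid is acceptable here because no sensitive groups are present.

**Step 10**
Reactants: 11; 14
Product: 15 Demethoxybisabolocurcumin ether (target)
Conditions: 14 + B2O3 (0.7 equiv), EtOAc, 40 °C; then 11, B(OBu)3, piperidine/AcOH (cat.), 40 °C; work‑up aq. NH4OAc/AcOH (pH ~5), 50 °C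
Reagents that add atoms: none (H2O is lost)
Why: The boron‑chelated diketone reacts only at its terminal CH3 with the aryl aldehyde (boron‑mediated Knoevenagel/aldol condensation), giving the E,E‑dienone. A mild pH‑5 work‑up is used instead of hot HCl to protect the acid‑labile allylic aryl ether and allylic alcohol.

## Compound list

| # | Name | SMILES | Role |
|---|---|---|---|
| 1 | (S)‑(+)‑carvone | CC1=CC[C@@H](CC1=O)C(C)=C | starting material |
| 2 | ethyl acrylate | C=CC(=O)OCC | starting material |
| 3 | ethyl (2E)‑3‑[(1S)‑4‑methyl‑5‑oxocyclohex‑3‑en‑1‑yl]but‑2‑enoate | C1C(=O)C(C)=CC[C@@H]1/C(C)=C/C(=O)OCC | intermediate |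
| 4 | ethyl (2E)‑3‑[(1S)‑5‑hydroxy‑4‑methylcyclohex‑3‑en‑1‑yl]but‑2‑enoate (carbinol epimers) | C1C(O)C(C)=CC[C@@H]1/C(C)=C/C(=O)OCC | intermediate |
| 5 | ethyl (3S)‑3‑[(1S)‑5‑hydroxy‑4‑methylcyclohex‑3‑en‑1‑yl]butanoate | C1C(O)C(C)=CC[C@@H]1[C@@H](C)CC(=O)OCC | intermediate |
| 6 | Weinreb amide of 5 | C1C(O)C(C)=CC[C@@H]1[C@@H](C)CC(=O)N(C)OC | intermediate |
| 7 | (6S)‑6‑[(1S)‑5‑hydroxy‑4‑methylcyclohex‑3‑en‑1‑yl]‑2‑methylhept‑2‑en‑4‑one | C1C(O)C(C)=CC[C@@H]1[C@@H](C)CC(=O)C=C(C)C | intermediate |
| 8 | (6S)‑2‑methyl‑6‑[(1R)‑4‑methylcyclohexa‑2,4‑dien‑1‑yl]hept‑2‑en‑4‑one | C1=CC(C)=CC[C@@H]1[C@@H](C)CC(=O)C=C(C)C | intermediate |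
| 9 | vinyl epoxide of 8 (O anti to side chain) | C1=C[C@@]2(C)O[C@H]2C[C@@H]1[C@@H](C)CC(=O)C=C(C)C | intermediate |
| 10 | vanillin | COc1cc(C=O)ccc1O | starting material |
| 11 | 4‑{[(1R,4S,6R)‑4‑hydroxy‑3‑methyl‑6‑[(2S)‑6‑methyl‑4‑oxohept‑5‑en‑2‑yl]cyclohex‑2‑en‑1‑yl]oxy}‑3‑methoxybenzaldehyde | COc1cc(C=O)ccc1O[C@H]1C=C(C)[C@@H](O)C[C@@H]1[C@@H](C)CC(=O)C=C(C)C | intermediate |
| 12 | 4‑hydroxybenzaldehyde | O=Cc1ccc(O)cc1 | starting material |
| 13 | acetylacetone | CC(=O)CC(C)=O | starting material |
| 14 | (E)‑1‑(4‑hydroxyphenyl)hex‑1‑ene‑3,5‑dione | CC(=O)CC(=O)/C=C/c1ccc(O)cc1 | intermediate |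
| 15 | Demethoxybisabolocurcumin ether | COc1cc(/C=C/C(O)=C/C(=O)/C=C/c2ccc(O)cc2)ccc1O[C@H]1C=C(C)[C@@H](O)C[C@@H]1[C@@H](C)CC(=O)C=C(C)C | target |

## Totals

- Total steps: 10 (Steps 1–8 and 10 are linear from carvone; Step 9 is a side branch).
- Longest linear sequence: 9 steps from (S)‑carvone.

## Three steps most likely to fail

1. **Step 1 (cross‑metathesis on the hindered isopropenyl group).** Fallback: change the bond construction to oxidative cleavage (OsO4 cat., NaIO4, 2,6‑lutidine) to the methyl ketone, then Horner–Wadsworth–Emmons olefination with triethyl phosphonoacetate to give the same enoate.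
2. **Step 3 (CuH enantio‑ and diastereocontrol at the side‑chain CH(CH3)).** Fallback: hydrolyse the enoate to the acid and use Ir/SpiroPAP or Ru–BINAP asymmetric hydrogenation of the β,β‑disubstituted acrylic acid, with the carboxylate directing and leaving the ring alkene alone.
3. **Step 8 (Pd cis‑1,4 opening; it also depends on the facial selectivity of Step 7).** Fallback: singlet‑oxygen [4+2] of 8 gives the endoperoxide. Thiourea reduction gives the cis‑diol. Selective TBS protection of the less hindered ring OH follows. The hindered OH is then arylated by SNAr with 4‑fluoro‑3‑methoxybenzaldehyde (NaH, DMF), which proceeds with retention, and TBAF removes the silyl group.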